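Early times in the beta run show two paths out of the starting material: target and cross product rise side by side, but the target levels off while the cross product keeps climbing. The problem stands as follows.

| flask | starting material | reagent | second substrate | temperature | remark | time |
|---|---|---|---|---|---|---|
| beta | 0.30 M | 0.18 M | 0.60 M | 35 °C | run made earlier |  |
| zeta | 0.60 M | 0.18 M | 0.60 M | 35 °C | run made earlier |  |
| Wednesday's | 0.30 M | 0.180 M (in portions, 2, over 4.0 min) | 0.600 M | 35 °C | first portion at the start, last at 4.0 min | 5.0 min |
| Thursday's | 0.30 M | 0.180 M | 0.600 M |  | everything together at the start at 5 °C, warmed to 35 °C at 4.0 min | 5.0 min |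
| Saturday's | 0.30 M (fed, over 4.0 min) | 0.180 M | 0.600 M |  | the addition at 5 °C, then warmed to 35 °C; the feed brings no volume worth counting | 5.0 min |
| Monday's | 0.30 M | 0.180 M | 0.600 M | 35 °C | everything together at the start | 5.0 min |
| Friday's | 0.30 M (fed, over 4.0 min) | 0.180 M | 0.600 M | 35 °C | all else is in the flask from the start; the feed brings no volume worth counting | 5.0 min |

beta run (percent of the starting material charged)

| time / min | cross product / % | target / % | starting material / % |
|---|---|---|---|
| 0.167 | 7.6 | 5.1 | 88.4 |
| 0.500 | 17.2 | 10.1 | 71.7 |
| 0.833 | 25.5 | 13.1 | 61.0 |
| 1.33 | 34.1 | 14.7 | 50.1 |
| 2.00 | 43.6 | 16.5 | 40.2 |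
| 2.50 | 48.0 | 16.3 | 35.2 |
| 3.00 | 52.8 | 16.6 | 29.8 |

zeta run (percent of the starting material charged)

| time / s | cross product / % | target / % | starting material / % |
|---|---|---|---|
| 10.0 | 6.5 | 5.4 | 88.3 |
| 15.0 | 9.9 | 7.2 | 83.0 |
| 25.0 | 15.7 | 8.3 | 76.7 |
| 40.0 | 20.3 | 11.7 | 68.9 |
| 50.0 | 24.6 | 11.6 | 63.4 |
| 80.0 | 33.3 | 13.0 | 54.6 |
| 90.0 | 34.6 | 13.8 | 50.6 |

(scatter of a reading: 0.5 percentage points)

- the analysis behind the earlier runs scatters by 0.5 percentage points, standard deviation
- the earlier runs do not show what temperature does; that part of a forecast is a guess

- the flask that comes out highest in amount of cross product, in percent of the starting material charged, or "all alike" when all lie within 1.5 percentage points (Wednesday's / Thursday's / Saturday's / Monday's / Friday's / all alike)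
- cross product at the end, in percent of the starting material charged, Wednesday's
- cross product at the end, in percent of the starting material charged, Thursday's
- cross product at the end, in percent of the starting material charged, Saturday's
- cross product at the end, in percent of the starting material charged, Monday's
- cross product at the end, in percent of the starting material charged, Friday's

From 2.00 min to 3.00 min the target reads 16.5% and then 16.6%, so I take the fall of the starting material in that stretch, from 40.2% to 29.8%, as the cross path working by itself. That reading gives a pseudo-first-order rate of 0.299 /min, with the second substrate already used counted inside it. Over 5.0 min it gives 1.50, the lifetime count N, meaning the time a portion of starting material spends in the warm flask divided by its lifetime on the cross path. A portion keeps exp(-N) of itself, here 22.4%.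

I read Monday's from this. I take the beta run's target of 16.6% off the charge first and let the count act on the rest, which gives 64.7% of cross product. Wednesday's has the same count, so one number cannot rank these two flasks, and I need a second step. Wednesday's starts with half the reagent, so as an estimate I halve the target to 8.30%, and the same reckoning gives 71.2%. In Friday's, averaging exp(-N) over the feed leaves 43.2%, so I reckon 56.8% of cross product before any target is taken off. Thursday's and Saturday's get 0.299 lifetimes warm, which leaves more starting material than either of those counts, at 74.1%, before a cold stretch that the runs cannot price.

The forecast names Wednesday's, with 70% for Wednesday's, 34% for Thursday's, 32% for Saturday's, 66% for Monday's and 56% for Friday's, and it says “the split dose halves early target loss”. My Monday's figure lies below its 66%, and my Wednesday's figure lies above its 70%.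

The flasks give 72.3% for Wednesday's, 31.9% for Thursday's, 30.1% for Saturday's, 64.1% for Monday's and 51.0% for Friday's, so Wednesday's comes out higher than the others, as forecast.

    reagent + target → over-reaction product (k = 0.00676 /M/s, Ea = 59.0 kJ/mol)
    second substrate + reagent → second product (k = 0.0372 /M/s, Ea = 65.0 kJ/mol)
    starting material + reagent → target (k = 0.0351 /M/s, Ea = 71.0 kJ/mol)
    starting material + second substrate → cross product (k = 0.0133 /M/s, Ea = 74.0 kJ/mol)
    (constants at 35 °C)

In Wednesday's at 1.20 min the second substrate goes into cross product 4.6 times as fast as into second product, and at 5.00 min the count of 1.50, acting on what the halved target leaves, gives 20.5% of starting material against the 16.4% standing in that flask. With Wednesday's left until 8.0 min the count grows to 2.39 and the same reckoning gives 8.36%, and that flask holds 8.1% of its starting material.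

(All runs were generated by integration with constants of no real substance, and the scatter is random.)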